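## Structural features

The target is a depside. Ring A (C3a, C4, C5, C6, C7, C7a) is fused along its C3a–C7a edge to the dihydrofuran ring B (O1, C2, C3). C2 carries the catechol ring C, C3 a free carboxylic acid, and C4 an (E)-acrylate whose carboxyl esterifies the secondary hydroxyl of methyl (R)-3-(3,4-dihydroxyphenyl)lactate (ring D).

Ring A is 1,2,3,4-tetrasubstituted: C3a (bond to C3), C4 (acrylate), C7 (hydroxyl) and C7a (O1) are contiguous, and only C5 and C6 carry hydrogen.

C2 (S) and C3 (S) are adjacent and trans on ring B. The third stereocentre (R) sits far away in the lactate unit and cannot be controlled by the other two.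

Fragile points:
- two catechols and a fifth phenol, all sensitive to oxidants;
- the C2–O1 bond, a benzylic aryl ether para to a ring C oxygen, which acid can ionise;
- the C3 hydrogen (α to carboxyl, benzylic, O1 in the β-position), so base epimerises it or opens ring B by retro-oxa-Michael reaction;
- the acrylate C=C, which forbids late hydrogenation;
- a methyl ester and a secondary alkyl ester beside a free acid, which forbid saponification.

The real difficulty is the crowded ring A with two neighbouring oxygens, one of them inside ring B, next to a trans stereo-pair. The phenol protection must then be removed without hydrogen, base or strong acid.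

The key step uses the shared C3a–C7a edge. With O1–C2–C3 as the tether of a 1,6-diyne, the inner alkyne carbons become C3a and C7a, the outer ones C4 and C7, and the only CH–CH edge of ring A (C5–C6) is acetylene.

## Logic of the disconnections

**31 ⇒ 30.** Cut the five phenolic O–benzyl bonds. Benzyl is the one phenol protection that survives every organometallic, basic, fluoride and oxidative step behind it. 30 is lipophilic, air-stable and chromatographable. The forward step must cleave five ethers without hydrogen (acrylate), base (C3–H, esters) or heat, which points to a boron Lewis acid at −78 °C with a cation scavenger.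

**30 ⇒ 28 ⇒ 27.** Take the C3 carboxyl back to CH2OH and then to its p-methoxybenzyl ether. The acidic C3–H is thus created only at the penultimate stage. The forward steps need a non-basic one-pot alcohol-to-acid oxidation, and an ether cleavage that leaves aryl benzyl ethers alone.

**27 ⇒ 21 + 26.** Cut the acrylate Cα=Cβ bond. The molecule splits into a benzofuran aldehyde and a lactate-derived phosphonate of similar size. The olefination must be E-selective, must not epimerise the lactate centre, and must precede C3 oxidation, because a 4-formyl 3-carboxylic acid would close to a hydroxylactone.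

**26 ⇒ 24 + 25; 24 ⇒ 23 ⇒ 22.** Cut the phosphonoacetate ester C–O bond, then two benzyl ethers and the methyl ester. The remote R centre comes from the chiral pool at no cost. The demand is only that no step enolises the α-oxygenated ester.

**21 ⇒ 20 ⇒ 19 ⇒ 17.** The C4 aldehyde goes back to CH2OH and then to the silyl ether. The C7 benzyl ether goes back to the phenol and then to a C7–Si bond. Silicon is needed because the alkyne that becomes C7a≡C7 cannot carry oxygen on both carbons. The forward step is an aryl C–Si oxidation; the fluoride it needs also frees the C4 alcohol, which saves a step.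

**17 ⇒ 15 + 16 (key).** Cut C3a–C7a, C4–C5 and C6–C7. Ring A and ring B disappear together, leaving an acyclic chain that holds both stereocentres and all four ring A substituents, plus 16. The forward step must cross-trimerise near room temperature and tolerate the alkynyl ether.

**15 ⇒ 13 ⇒ 10 + 11.** Cut C7–Si, then the O1–C7a bond. The two carbons C7 and C7a come from 11. The forward steps need strong base at low temperature and cold, acid-free handling of 15.

**10 ⇒ 7 + 8.** Cut C2–C3. One C–C bond formation sets both stereocentres from an aromatic aldehyde and a propargylic electrophile. The demands are transfer of chirality from 7 and anti selectivity, which maps onto 2,3-trans.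

**7 ⇒ 6 ⇒ 5 ⇒ 4 ⇒ 1 + 2.** Cut the carbinol–alkyne C–C bond and set the carbinol centre by reducing the ynone. All carbons come from two small building blocks. The demand is an enantioselective reduction that tells alkynyl from alkoxymethyl.

## Other disconnections considered

**Alternative 1:** Enzymatic closure of ring B.
- Cut: C2–O1 only.
- Forward key step: a flavin-dependent 4-alkylphenol oxidase of the vanillyl alcohol oxidase family would take hydride from the C2 methylene of the unprotected seco-acid (2R)-3-(3,4-dihydroxyphenyl)-2-(6-formyl-2,3-dihydroxyphenyl)propanoic acid A1. The C7a hydroxyl would add to the p-quinone methide to give (2S,3S)-2-(3,4-dihydroxyphenyl)-4-formyl-7-hydroxy-2,3-dihydro-1-benzofuran-3-carboxylic acid A2.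
- In favour: no protecting groups at all. It avoids the final deprotection that burdens the chosen plan, and here it is clearly the better plan. C2 would be set trans to C3, which is also the thermodynamic outcome, so on this point it equals the chosen plan.
- Against: enzymes of this class are known for small 4-alkylphenols. A1 is branched next to the reacting methylene and carries catechols that may themselves be oxidised. Water competes for the quinone methide. A1 needs its own enantioselective synthesis with a racemisation-prone α-aryl acid, and the same 1,2,3,4-substituted ring A must still be made. A2 is a 4-formyl 3-acid that should rest as a hydroxylactone, which complicates the olefination.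
- Comparison: structurally it solves ring B only and postpones ring A, whereas the chosen plan makes both rings at once. Mechanistically it is a polar conjugate addition against an organometallic cycloaddition. It would be shorter after A1, but not once the route to A1 is counted.

**Alternative 2:** Aryne closure with C7 oxygenation.
- Cut: O1–C7a and C7–O.
- Forward key step: n-BuLi would convert (1S,2R)-1-[3,4-bis(benzyloxy)phenyl]-2-(3-bromo-2-fluorophenyl)-3-[(tert-butyldimethylsilyl)oxy]propan-1-ol A3 into its alkoxide and, by Br–Li exchange and loss of LiF, into the C7–C7a aryne. The alkoxide would add at C7a, and the C7 aryllithium would be borylated and oxidised to (2S,3R)-2-[3,4-bis(benzyloxy)phenyl]-3-{[(tert-butyldimethylsilyl)oxy]methyl}-2,3-dihydro-1-benzofuran-7-ol A4.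
- In favour: A3 is the type of compound that an auxiliary-controlled syn-aldol addition to 8 gives. That is a more widely practised way to set the two centres than the allenylzinc addition, so the alternative is better on stereocontrol. The regiochemistry of O1 and the C7 oxygen is as secure as in the chosen plan (equal). No labile alkynyl ether is involved (better).
- Against: A4 has no carbon at C4. The acrylate must later be forced onto the most hindered ring A position, for example by carboxylate-directed C–H olefination with hot base on the epimerisable acid. Butyllithium also meets benzylic ethers and can add to the aryne.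
- Comparison: structurally it delivers two of the four ring A substituents, the chosen plan all four. Mechanistically it is anionic against metal-catalysed. The step count to A4 is similar, but to the target it is longer because of C4.

**Alternative 3:** Biomimetic oxidative cross-coupling.
- Cut: C3–C3a and C2–O1.
- Forward key step: Ag2O would oxidise 4-benzyl-3-{(2E)-3-[3-(benzyloxy)-4-hydroxyphenyl]prop-2-enoyl}-1,3-oxazolidin-2-one A5 (using the auxiliary enantiomer that gives 2S,3S) and tert-butyl (2E)-3-[4-(benzyloxy)-2-bromo-5-hydroxyphenyl]prop-2-enoate A6 to phenoxyl radicals. C8 of A5 would join the ring carbon of A6 between side chain and hydroxyl, and the phenol would add to the quinone methide. The product would be tert-butyl (2E)-3-[(2S,3S)-3-[(4-benzyl-2-oxo-1,3-oxazolidin-3-yl)carbonyl]-7-(benzyloxy)-2-[3-(benzyloxy)-4-hydroxyphenyl]-5-bromo-2,3-dihydro-1-benzofuran-4-yl]prop-2-enoate A7.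
- In favour: it is the most convergent of all. Both ring B bonds and both stereocentres form in one step, C3 is already a carboxyl derivative and C4 already carries its acrylate. On step economy and oxidation-state economy it is better than the chosen plan. The trans preference is intrinsic (equal).
- Against: two different phenoxyl radicals couple statistically, so homodimers are expected. A6 must react at its most hindered ring position, with C–O coupling as a competitor. Auxiliaries control the face of radical couplings only moderately. Afterwards the bromide must go without touching two alkenes, the imide must be cleaved with peroxide or hydroxide next to the base-sensitive C3, and the tert-butyl ester exchanged for the lactate. The benzyl/alkene deprotection problem is the same as in the chosen plan (equal).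
- Comparison: structurally the substitution pattern depends on radical site selectivity, whereas in the chosen plan the tether locks it. Mechanistically it is a radical coupling against an organometallic cycloaddition. It is the shortest on paper but the least predictable.

Key step: step 8

**Remarks on the chemistry (before the steps)**
- Assumption: 1 (the TBS ether of propargyl alcohol) and 2 (the PMB ether of glycolaldehyde) are taken as catalogue compounds. If not, each is one routine step from propargyl alcohol or from a bis-PMB but-2-ene-1,4-diol.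
- Correction of naming: 15 is an alkyl alkynyl ether silylated on carbon (a 1-alkoxy-2-silylalkyne), not an O-silylated ynolate, and is treated as such.
- Correction of descriptors: the ring carbon that is 3S in the target is 3R in 17–28 (and 2R in 10) with unchanged geometry, because CH2O ranks below C2 while CHO and CO2H rank above it.
- Correction of order: fluoride activation for the C–Si oxidation also removes the TBS group, so both happen in step 9. The C4 aldehyde is olefinated before C3 is oxidised. The final debenzylation cannot be a hydrogenolysis.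

## Steps

Step 1
Reactants: 1 tert-butyldimethyl(prop-2-yn-1-yloxy)silane; 2 2-[(4-methoxybenzyl)oxy]acetaldehyde
Product: 4 rac-5-[(tert-butyldimethylsilyl)oxy]-1-[(4-methoxybenzyl)oxy]pent-3-yn-2-ol, via lithium acetylide 3 (not isolated)
Conditions: n-BuLi, THF, −78 °C; then 2, −78 → −20 °C; aq NH4Cl
Reagents that add atoms: none
Why: Deprotonation of the terminal alkyne gives acetylide 3, which adds 1,2 to the aldehyde at low temperature faster than it enolises it (acetylide addition); the racemic carbinol is acceptable because this centre is erased in step 2.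

Step 2
Reactants: 4 racemic propargylic alcohol
Product: 5 5-[(tert-butyldimethylsilyl)oxy]-1-[(4-methoxybenzyl)oxy]pent-3-yn-2-one
Conditions: activated MnO2 (15 equiv), CH2Cl2, rt; filter, use at once
Reagents that add atoms: none
Why: MnO2 oxidises propargylic alcohols under neutral conditions and leaves PMB and TBS ethers alone; the ynone is a Michael acceptor and is therefore not stored.

Step 3
Reactants: 5 ynone
Product: 6 (2S)-5-[(tert-butyldimethylsilyl)oxy]-1-[(4-methoxybenzyl)oxy]pent-3-yn-2-ol
Conditions: Ru[(R,R)-TsDPEN](p-cymene) (1 mol %), i-PrOH, rt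
Reagents that add atoms: none
Why: Noyori asymmetric transfer hydrogenation: the Ru–H/N–H pair delivers hydrogen through a six-membered transition state in which the alkynyl group sits next to the arene ligand, so alkynyl against alkoxymethyl decides the face; the (R,R)-ligand gives the arrangement that is named R for alkynyl methyl carbinols and S here, because CH2OPMB outranks the alkynyl carbon; base-free 2-propanol avoids conjugate addition to the ynone.

Step 4
Reactants: 6 (S)-propargylic alcohol
Product: 7 (2S)-5-[(tert-butyldimethylsilyl)oxy]-1-[(4-methoxybenzyl)oxy]pent-3-yn-2-yl methanesulfonate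
Conditions: MsCl, Et3N, CH2Cl2, −78 → 0 °C; used crude
Reagents that add atoms: methanesulfonyl chloride, CS(=O)(=O)Cl
Why: O-sulfonylation with retention gives the leaving group for the SN2′ oxidative addition of step 5; propargylic mesylates do not store well and are not chromatographed.

Step 5
Reactants: 7 (S)-mesylate; 8 3,4-bis(benzyloxy)benzaldehyde
Product: 10 (1S,2R)-1-[3,4-bis(benzyloxy)phenyl]-5-[(tert-butyldimethylsilyl)oxy]-2-{[(4-methoxybenzyl)oxy]methyl}pent-3-yn-1-ol, via allenylzinc 9 (not isolated)
Conditions: Pd(OAc)2 (5 mol %), PPh3 (5 mol %), Et2Zn (3 equiv), THF, −78 → −20 °C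
Reagents that add atoms: none
Why: Zerovalent palladium formed in situ displaces the mesylate anti in an SN2′ sense, transmetallation gives allenylzinc 9 with central-to-axial chirality transfer, and 9 adds to 8 through a closed six-membered SE2′ transition state (palladium/zinc propargylic umpolung); the C–C bond forms on the face opposite to the departed mesylate, so (S)-7 gives 2R, and the aryl group avoids the CH2OPMB group in the chair, which gives the anti (1S) carbinol that maps onto 2,3-trans.

Step 6
Reactants: 10 homopropargylic alcohol; 11 trichloroethylene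
Product: 13 (E)-1,2-dichlorovinyl ether of 10 (tert-butyl{[(4R,5S)-5-[3,4-bis(benzyloxy)phenyl]-5-{[(E)-1,2-dichloroethenyl]oxy}-4-{[(4-methoxybenzyl)oxy]methyl}pent-2-yn-1-yl]oxy}dimethylsilane), via dichloroacetylene 12 (not isolated)
Conditions: KH (2.2 equiv), THF, 0 °C; then 11 (1.2 equiv), −50 °C → rt
Reagents that add atoms: none
Why: Base turns 11 into dichloroacetylene 12 in solution, and anti addition of the potassium alkoxide across 12 followed by protonation gives the (E)-dichlorovinyl ether; no bond to either stereocentre is broken, and 12 is generated and consumed in dilute solution, which is the safe way to handle it.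

Step 7
Reactants: 13 dichlorovinyl ether
Product: 15 benzyl({[(1S,2R)-1-[3,4-bis(benzyloxy)phenyl]-5-[(tert-butyldimethylsilyl)oxy]-2-{[(4-methoxybenzyl)oxy]methyl}pent-3-yn-1-yl]oxy}ethynyl)dimethylsilane, via lithium alkynyl ether 14 (not isolated)
Conditions: n-BuLi (2.4 equiv), THF, −78 → −40 °C; BnMe2SiCl, −78 → 0 °C; Et3N-deactivated silica, store cold
Reagents that add atoms: benzyl(chloro)dimethylsilane, C[Si](C)(Cl)Cc1ccccc1
Why: n-BuLi removes the vinylic proton, chloride is lost to give the chloroalkynyl ether, and chlorine–lithium exchange gives 14, which is silylated on carbon (dehydrochlorination, halogen–metal exchange, C-silylation); the product is kept at or below 0 °C and away from acid because benzylic alkynyl ethers with a β-hydrogen fragment on warming and hydrate on acid.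

Step 8
Reactants: 15 diyne; 16 acetylene
Product: 17 (2S,3R)-7-[benzyl(dimethyl)silyl]-2-[3,4-bis(benzyloxy)phenyl]-4-{[(tert-butyldimethylsilyl)oxy]methyl}-3-{[(4-methoxybenzyl)oxy]methyl}-2,3-dihydro-1-benzofuran
Conditions: RhCl(PPh3)3 (5–10 mol %), acetylene (1 atm, acetone-free), toluene, 25 → 40 °C, slow addition of 15
Reagents that add atoms: none
Why: Loss of phosphine from RhCl(PPh3)3 lets both alkynes of 15 bind, and oxidative coupling gives a rhodacyclopentadiene of trivalent rhodium; this C–C coupling forms C3a–C7a and, because the alkynes are joined through O1–C2–C3, closes the five-membered ring B. Acetylene 16 then inserts (C4–C5) and reductive elimination forms C6–C7, closing the six-membered aromatic ring A and returning monovalent rhodium. The closest known reaction type is the rhodium-catalysed cross-cyclotrimerisation of heteroatom-tethered 1,6-diynes (ynamide or alkynyl ether tethers) with acetylene to indolines and 2,3-dihydrobenzofurans. No stereocentre is formed; C2 and C3 are sp3 atoms of the tether and the neutral conditions cannot epimerise them, so the anti relationship of 10 becomes 2,3-trans. Regiochemistry needs no control, since the tether fixes C3a/C7a as inner and C4/C7 as outer carbons and acetylene is symmetric, so CH2OTBS must end at C4 and silicon at C7. The selectivity that is needed is cross- over homo-trimerisation: both alkynes of 15 are internal and hindered and cannot compete with acetylene for insertion, and saturation with acetylene plus slow addition of 15 suppresses diyne dimers, while benzene from acetylene alone is volatile. The silyl group takes the α-position of the metallacycle, which bulky groups prefer. The temperature stays at or below 40 °C because the alkynyl ether would otherwise fragment.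

Step 9
Reactants: 17 cyclotrimer
Product: 19 (2S,3R)-2-[3,4-bis(benzyloxy)phenyl]-4-(hydroxymethyl)-3-{[(4-methoxybenzyl)oxy]methyl}-2,3-dihydro-1-benzofuran-7-ol, via aryldimethylsilanol 18 (not isolated)
Conditions: TBAF (3.5 equiv), THF, 0 °C → rt; then KHCO3, 30 % H2O2, MeOH, rt → 40 °C
Reagents that add atoms: hydrogen peroxide, OO
Why: Tamao oxidation after fluoride activation: fluoride cleaves the benzyl–silicon bond to give silanol 18 and removes the TBS ether in the same pot, then basic peroxide induces the aryl shift from silicon to oxygen at the same carbon, giving the C7 phenol; PMB and benzyl ethers and both stereocentres are inert to fluoride and to bicarbonate/peroxide.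

Step 10
Reactants: 19 phenol–benzylic alcohol
Product: 20 [(2S,3R)-7-(benzyloxy)-2-[3,4-bis(benzyloxy)phenyl]-3-{[(4-methoxybenzyl)oxy]methyl}-2,3-dihydro-1-benzofuran-4-yl]methanol
Conditions: BnBr (1.1 equiv), K2CO3, DMF, rt
Reagents that add atoms: benzyl bromide, BrCc1ccccc1
Why: Williamson etherification; carbonate deprotonates only the phenol, so the benzylic alcohol stays free.

Step 11
Reactants: 20 benzylic alcohol
Product: 21 (2S,3R)-7-(benzyloxy)-2-[3,4-bis(benzyloxy)phenyl]-3-{[(4-methoxybenzyl)oxy]methyl}-2,3-dihydro-1-benzofuran-4-carbaldehyde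
Conditions: activated MnO2, CH2Cl2, rt
Reagents that add atoms: none
Why: MnO2 oxidises the benzylic alcohol to the aldehyde and stops there; the C3 hydroxymethyl is still a PMB ether, so no lactol can form with the new aldehyde.

Step 12
Reactants: 22 (R)-3-(3,4-dihydroxyphenyl)lactic acid (danshensu)
Product: 23 methyl (2R)-3-(3,4-dihydroxyphenyl)-2-hydroxypropanoate
Conditions: MeOH, p-TsOH·H2O (5 mol %), 60 °C, N2
Reagents that add atoms: methanol, CO
Why: Fischer esterification; acid does not touch the stereocentre, and nitrogen protects the catechol from air.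

Step 13
Reactants: 23 methyl ester
Product: 24 methyl (2R)-3-[3,4-bis(benzyloxy)phenyl]-2-hydroxypropanoate
Conditions: BnBr (2.2 equiv), K2CO3, acetone, 50 °C, N2
Reagents that add atoms: benzyl bromide, BrCc1ccccc1
Why: Williamson etherification; carbonate deprotonates the two phenols but neither the secondary hydroxyl nor the ester α-carbon, so the R centre is kept.

Step 14
Reactants: 24 hydroxy ester; 25 diethylphosphonoacetic acid
Product: 26 methyl (2R)-3-[3,4-bis(benzyloxy)phenyl]-2-{[(diethoxyphosphoryl)acetyl]oxy}propanoate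
Conditions: EDC·HCl, DMAP (10 mol %), CH2Cl2, 0 °C → rt
Reagents that add atoms: none
Why: Steglich-type carbodiimide esterification of the secondary alcohol under near-neutral conditions gives the olefination reagent with the lactate centre intact.

Step 15
Reactants: 21 aldehyde; 26 phosphonate
Product: 27 methyl (2R)-2-{[(2E)-3-[(2S,3R)-7-(benzyloxy)-2-[3,4-bis(benzyloxy)phenyl]-3-{[(4-methoxybenzyl)oxy]methyl}-2,3-dihydro-1-benzofuran-4-yl]prop-2-enoyl]oxy}-3-[3,4-bis(benzyloxy)phenyl]propanoate
Conditions: LiCl, i-Pr2NEt, MeCN, rt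
Reagents that add atoms: none
Why: Horner–Wadsworth–Emmons olefination under Masamune–Roush conditions: lithium chelation makes the phosphonoacetate acidic enough for a tertiary amine that is too weak to epimerise the acyloxy ester centre, and the stabilised anion gives the (E)-alkene with an aryl aldehyde; C3 is still a protected alcohol, so no pseudo-acid interferes.

Step 16
Reactants: 27 PMB ether
Product: 28 methyl (2R)-2-{[(2E)-3-[(2S,3R)-7-(benzyloxy)-2-[3,4-bis(benzyloxy)phenyl]-3-(hydroxymethyl)-2,3-dihydro-1-benzofuran-4-yl]prop-2-enoyl]oxy}-3-[3,4-bis(benzyloxy)phenyl]propanoate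
Conditions: DDQ (1.3 equiv), CH2Cl2/pH 7 buffer (10:1), 0 °C
Reagents that add atoms: none
Why: Oxidative PMB cleavage (hydride abstraction to the oxocarbenium ion, then hydrolysis); plain benzyl aryl ethers are not oxidised at 0 °C, and the small excess and low temperature guard against dehydrogenation of ring B.

Step 17
Reactants: 28 primary alcohol
Product: 30 (2S,3S)-7-(benzyloxy)-2-[3,4-bis(benzyloxy)phenyl]-4-[(1E)-3-{[(2R)-3-[3,4-bis(benzyloxy)phenyl]-1-methoxy-1-oxopropan-2-yl]oxy}-3-oxoprop-1-en-1-yl]-2,3-dihydro-1-benzofuran-3-carboxylic acid, via C3 aldehyde 29 (not isolated)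
Conditions: TEMPO (20 mol %), PhI(OAc)2 (2.5 equiv), MeCN/H2O (1:1), rt
Reagents that add atoms: water, O
Why: Oxoammonium oxidation in aqueous acetonitrile takes the alcohol through aldehyde 29 and its hydrate to the acid in one pot; the medium is weakly acidic, so the C3 proton is not removed, any epimerisation at the aldehyde stage would converge on the more stable trans isomer, and no free phenol is present for the trivalent iodine oxidant to attack.

Step 18
Reactants: 30 pentabenzyl acid
Product: 31 (2S,3S)-2-(3,4-dihydroxyphenyl)-4-[(1E)-3-{[(2R)-3-(3,4-dihydroxyphenyl)-1-methoxy-1-oxopropan-2-yl]oxy}-3-oxoprop-1-en-1-yl]-7-hydroxy-2,3-dihydro-1-benzofuran-3-carboxylic acid (target)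
Conditions: BCl3 (1 M in CH2Cl2, 15 equiv), C6HMe5 (20 equiv), CH2Cl2, −78 °C; MeOH quench at −78 °C; reversed-phase purification
Reagents that add atoms: none
Why: Lewis acid debenzylation: BCl3 binds the aryl benzyl ether oxygens and pentamethylbenzene traps the benzyl cations by Friedel–Crafts alkylation, which prevents C-benzylation of the catechols; at −78 °C the methyl ester, depside ester, acrylate and acid are inert, and because 2,3-trans is the thermodynamic arrangement a reversible ionisation at C2 would not alter the configuration fixed at C3.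

## Compound list

1 | tert-butyldimethyl(prop-2-yn-1-yloxy)silane | C#CCO[Si](C)(C)C(C)(C)C | starting material
2 | 2-[(4-methoxybenzyl)oxy]acetaldehyde | O=CCOCc1ccc(OC)cc1 | starting material
3 | {3-[(tert-butyldimethylsilyl)oxy]prop-1-yn-1-yl}lithium | [Li]C#CCO[Si](C)(C)C(C)(C)C | intermediate
4 | rac-5-[(tert-butyldimethylsilyl)oxy]-1-[(4-methoxybenzyl)oxy]pent-3-yn-2-ol | CC(C)(C)[Si](C)(C)OCC#CC(O)COCc1ccc(OC)cc1 | intermediate
5 | 5-[(tert-butyldimethylsilyl)oxy]-1-[(4-methoxybenzyl)oxy]pent-3-yn-2-one | CC(C)(C)[Si](C)(C)OCC#CC(=O)COCc1ccc(OC)cc1 | intermediate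
6 | (2S)-5-[(tert-butyldimethylsilyl)oxy]-1-[(4-methoxybenzyl)oxy]pent-3-yn-2-ol | CC(C)(C)[Si](C)(C)OCC#C[C@H](O)COCc1ccc(OC)cc1 | intermediate
7 | (2S)-5-[(tert-butyldimethylsilyl)oxy]-1-[(4-methoxybenzyl)oxy]pent-3-yn-2-yl methanesulfonate | CC(C)(C)[Si](C)(C)OCC#C[C@H](OS(C)(=O)=O)COCc1ccc(OC)cc1 | intermediate
8 | 3,4-bis(benzyloxy)benzaldehyde | O=Cc1ccc(OCc2ccccc2)c(OCc2ccccc2)c1 | starting material
9 | ethyl{(aS)-1-[(tert-butyldimethylsilyl)oxy]-5-[(4-methoxybenzyl)oxy]penta-2,3-dien-2-yl}zinc | CC[Zn]C(CO[Si](C)(C)C(C)(C)C)=[C@]=C(COCc1ccc(OC)cc1)[H] | intermediate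
10 | (1S,2R)-1-[3,4-bis(benzyloxy)phenyl]-5-[(tert-butyldimethylsilyl)oxy]-2-{[(4-methoxybenzyl)oxy]methyl}pent-3-yn-1-ol | CC(C)(C)[Si](C)(C)OCC#C[C@H](COCc1ccc(OC)cc1)[C@@H](c1ccc(OCc2ccccc2)c(OCc2ccccc2)c1)O | intermediate
11 | trichloroethylene | ClC=C(Cl)Cl | starting material
12 | dichloroacetylene | ClC#CCl | intermediate
13 | tert-butyl{[(4R,5S)-5-[3,4-bis(benzyloxy)phenyl]-5-{[(E)-1,2-dichloroethenyl]oxy}-4-{[(4-methoxybenzyl)oxy]methyl}pent-2-yn-1-yl]oxy}dimethylsilane | CC(C)(C)[Si](C)(C)OCC#C[C@H](COCc1ccc(OC)cc1)[C@@H](c1ccc(OCc2ccccc2)c(OCc2ccccc2)c1)O/C(Cl)=C\Cl | intermediate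
14 | ({[(1S,2R)-1-[3,4-bis(benzyloxy)phenyl]-5-[(tert-butyldimethylsilyl)oxy]-2-{[(4-methoxybenzyl)oxy]methyl}pent-3-yn-1-yl]oxy}ethynyl)lithium | CC(C)(C)[Si](C)(C)OCC#C[C@H](COCc1ccc(OC)cc1)[C@@H](c1ccc(OCc2ccccc2)c(OCc2ccccc2)c1)OC#C[Li] | intermediate
15 | benzyl({[(1S,2R)-1-[3,4-bis(benzyloxy)phenyl]-5-[(tert-butyldimethylsilyl)oxy]-2-{[(4-methoxybenzyl)oxy]methyl}pent-3-yn-1-yl]oxy}ethynyl)dimethylsilane | CC(C)(C)[Si](C)(C)OCC#C[C@H](COCc1ccc(OC)cc1)[C@@H](c1ccc(OCc2ccccc2)c(OCc2ccccc2)c1)OC#C[Si](C)(C)Cc1ccccc1 | intermediate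
16 | acetylene | C#C | starting material
17 | (2S,3R)-7-[benzyl(dimethyl)silyl]-2-[3,4-bis(benzyloxy)phenyl]-4-{[(tert-butyldimethylsilyl)oxy]methyl}-3-{[(4-methoxybenzyl)oxy]methyl}-2,3-dihydro-1-benzofuran | CC(C)(C)[Si](C)(C)OCc1ccc([Si](C)(C)Cc3ccccc3)c2c1[C@H](COCc1ccc(OC)cc1)[C@@H](c1ccc(OCc3ccccc3)c(OCc3ccccc3)c1)O2 | intermediate
18 | [(2S,3R)-2-[3,4-bis(benzyloxy)phenyl]-4-(hydroxymethyl)-3-{[(4-methoxybenzyl)oxy]methyl}-2,3-dihydro-1-benzofuran-7-yl]dimethylsilanol | OCc1ccc([Si](C)(C)O)c2c1[C@H](COCc1ccc(OC)cc1)[C@@H](c1ccc(OCc3ccccc3)c(OCc3ccccc3)c1)O2 | intermediate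
19 | (2S,3R)-2-[3,4-bis(benzyloxy)phenyl]-4-(hydroxymethyl)-3-{[(4-methoxybenzyl)oxy]methyl}-2,3-dihydro-1-benzofuran-7-ol | OCc1ccc(O)c2c1[C@H](COCc1ccc(OC)cc1)[C@@H](c1ccc(OCc3ccccc3)c(OCc3ccccc3)c1)O2 | intermediate
20 | [(2S,3R)-7-(benzyloxy)-2-[3,4-bis(benzyloxy)phenyl]-3-{[(4-methoxybenzyl)oxy]methyl}-2,3-dihydro-1-benzofuran-4-yl]methanol | OCc1ccc(OCc3ccccc3)c2c1[C@H](COCc1ccc(OC)cc1)[C@@H](c1ccc(OCc3ccccc3)c(OCc3ccccc3)c1)O2 | intermediate
21 | (2S,3R)-7-(benzyloxy)-2-[3,4-bis(benzyloxy)phenyl]-3-{[(4-methoxybenzyl)oxy]methyl}-2,3-dihydro-1-benzofuran-4-carbaldehyde | O=Cc1ccc(OCc3ccccc3)c2c1[C@H](COCc1ccc(OC)cc1)[C@@H](c1ccc(OCc3ccccc3)c(OCc3ccccc3)c1)O2 | intermediate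
22 | (R)-3-(3,4-dihydroxyphenyl)lactic acid (danshensu) | O=C(O)[C@@H](Cc1ccc(O)c(O)c1)O | starting material
23 | methyl (2R)-3-(3,4-dihydroxyphenyl)-2-hydroxypropanoate | COC(=O)[C@@H](Cc1ccc(O)c(O)c1)O | intermediate
24 | methyl (2R)-3-[3,4-bis(benzyloxy)phenyl]-2-hydroxypropanoate | COC(=O)[C@@H](Cc1ccc(OCc2ccccc2)c(OCc2ccccc2)c1)O | intermediate
25 | diethylphosphonoacetic acid | OC(=O)CP(=O)(OCC)OCC | starting material
26 | methyl (2R)-3-[3,4-bis(benzyloxy)phenyl]-2-{[(diethoxyphosphoryl)acetyl]oxy}propanoate | COC(=O)[C@@H](Cc1ccc(OCc2ccccc2)c(OCc2ccccc2)c1)OC(=O)CP(=O)(OCC)OCC | intermediate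
27 | methyl (2R)-2-{[(2E)-3-[(2S,3R)-7-(benzyloxy)-2-[3,4-bis(benzyloxy)phenyl]-3-{[(4-methoxybenzyl)oxy]methyl}-2,3-dihydro-1-benzofuran-4-yl]prop-2-enoyl]oxy}-3-[3,4-bis(benzyloxy)phenyl]propanoate | COC(=O)[C@@H](Cc1ccc(OCc2ccccc2)c(OCc2ccccc2)c1)OC(=O)/C=C/c1ccc(OCc3ccccc3)c2c1[C@H](COCc1ccc(OC)cc1)[C@@H](c1ccc(OCc3ccccc3)c(OCc3ccccc3)c1)O2 | intermediate
28 | methyl (2R)-2-{[(2E)-3-[(2S,3R)-7-(benzyloxy)-2-[3,4-bis(benzyloxy)phenyl]-3-(hydroxymethyl)-2,3-dihydro-1-benzofuran-4-yl]prop-2-enoyl]oxy}-3-[3,4-bis(benzyloxy)phenyl]propanoate | COC(=O)[C@@H](Cc1ccc(OCc2ccccc2)c(OCc2ccccc2)c1)OC(=O)/C=C/c1ccc(OCc3ccccc3)c2c1[C@H](CO)[C@@H](c1ccc(OCc3ccccc3)c(OCc3ccccc3)c1)O2 | intermediate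
29 | methyl (2R)-2-{[(2E)-3-[(2S,3S)-7-(benzyloxy)-2-[3,4-bis(benzyloxy)phenyl]-3-formyl-2,3-dihydro-1-benzofuran-4-yl]prop-2-enoyl]oxy}-3-[3,4-bis(benzyloxy)phenyl]propanoate | COC(=O)[C@@H](Cc1ccc(OCc2ccccc2)c(OCc2ccccc2)c1)OC(=O)/C=C/c1ccc(OCc3ccccc3)c2c1[C@H](C=O)[C@@H](c1ccc(OCc3ccccc3)c(OCc3ccccc3)c1)O2 | intermediate
30 | (2S,3S)-7-(benzyloxy)-2-[3,4-bis(benzyloxy)phenyl]-4-[(1E)-3-{[(2R)-3-[3,4-bis(benzyloxy)phenyl]-1-methoxy-1-oxopropan-2-yl]oxy}-3-oxoprop-1-en-1-yl]-2,3-dihydro-1-benzofuran-3-carboxylic acid | COC(=O)[C@@H](Cc1ccc(OCc2ccccc2)c(OCc2ccccc2)c1)OC(=O)/C=C/c1ccc(OCc3ccccc3)c2c1[C@H](C(=O)O)[C@@H](c1ccc(OCc3ccccc3)c(OCc3ccccc3)c1)O2 | intermediate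
31 | (2S,3S)-2-(3,4-dihydroxyphenyl)-4-[(1E)-3-{[(2R)-3-(3,4-dihydroxyphenyl)-1-methoxy-1-oxopropan-2-yl]oxy}-3-oxoprop-1-en-1-yl]-7-hydroxy-2,3-dihydro-1-benzofuran-3-carboxylic acid | COC(=O)[C@@H](Cc1ccc(O)c(O)c1)OC(=O)/C=C/c1ccc(O)c2c1[C@H](C(=O)O)[C@@H](c1ccc(O)c(O)c1)O2 | target

## Step count and least certain steps

Total: 18 steps. Longest linear sequence: 15 steps (steps 1–11 and 15–18); the lactate branch is steps 12–14.

**Step 8 (key step).** The likely failure is fragmentation of the benzylic alkynyl ether (retro-ene loss of a silylketene, sigmatropic shift, hydration) outrunning a slow oxidative coupling of two fully substituted, silyl-capped alkynes, while acetylene is used up by self-trimerisation. The cause is that the thermal ceiling of 15 (about 40 °C) is close to the temperature at which hindered diynes begin to couple at rhodium.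

The fallback replaces the alkynyl ether by a temporary silicon tether and closes ring B afterwards. It sets out from 10, returns at 17, and also by-passes steps 6 and 7. Ethynylmagnesium bromide and BnMe2SiCl give benzyl(ethynyl)dimethylsilane F1. Deprotonation of F1 (EtMgBr) and quenching with excess Me2SiCl2 give {[benzyl(dimethyl)silyl]ethynyl}(chloro)dimethylsilane F2. Alcohol 10 is silylated with F2 (Et3N, DMAP, CH2Cl2) to the silyl ether 1,7-diyne F3, which has no labile O–C(sp) bond. RhCl(PPh3)3 and acetylene then give the benzo-fused oxasiline F4, now at any temperature the catalyst needs. Fluoride-free Tamao oxidation (H2O2, KHCO3, THF/MeOH) attacks only the silicon that carries oxygen and gives the phenol alcohol F5, with BnMe2Si and TBS intact. Mild acid (PPTS, CH2Cl2, 0 °C) ionises the benzylic alcohol, and the phenol closes C2–O1 trans to the C3 substituent to give 17.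

**Step 5.** The likely failures are loss of anti selectivity (aromatic aldehydes react through looser transition states), β-elimination of the alkoxy groups that flank the metal-bearing carbon in the allenyl and propargyl forms, and racemisation of the allenylpalladium species by zerovalent palladium.

The fallback uses an isolable allenylboron reagent. It sets out from 6 and returns at 10. Alcohol 6 is converted (ClCO2Me, pyridine) into (2S)-5-[(tert-butyldimethylsilyl)oxy]-1-[(4-methoxybenzyl)oxy]pent-3-yn-2-yl methyl carbonate F6. Copper-catalysed anti SN2′ borylation (CuCl, Xantphos, KO-t-Bu, B2pin2, THF; monovalent copper boryl) gives the allenyl pinacolboronate F7 with central-to-axial chirality transfer. F7 is configurationally stable, carries no β-leaving group on a reactive metal, and adds to 8 on warming through a tight six-membered transition state to give 10 with the same sense of induction.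

**Step 9.** The likely failure is that fluoride at silicon expels the ortho-alkoxy-stabilised aryl group in competition with benzyl, giving protodesilylation at C7, and that the hindered aryl–silicon bond then oxidises slowly.

The fallback uses a silicon that already carries oxygen, so no C–Si bond has to be cleaved before oxidation. It sets out from 13 and returns at 19. Lithiation as in step 7 gives 14, which is quenched with excess Me2SiCl2 and then i-PrOH/Et3N to give the (isopropoxy)dimethylsilyl alkynyl ether F8. Cyclotrimerisation as in step 8 gives the aryl(isopropoxy)dimethylsilane F9. TBAF, KHCO3 and H2O2 in THF/MeOH oxidise it directly and remove the TBS group in the same pot, giving 19.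

**Step 18.** The likely failure is what happens to the liberated polyphenolic acid rather than the ether cleavage itself. Boron bound to the C3 carboxylate and to the C7 oxygen sits next to the ionisable C2–O1 bond. Any partially or C-benzylated congeners cannot be separated from a product that does not tolerate silica. The product also has to be freed from boron residues.

The fallback moves the Lewis acid step one stage back and ends with a fluoride desilylation. It sets out from 28 and returns at 31. BCl3/C6HMe5 at −78 °C on 28 gives the hexol F10. The crude hexol is silylated (TBSCl, imidazole, DMF) to the hexakis-TBS ether F11, which can be purified on silica. PPTS in MeOH removes only the alkyl silyl ether to give the primary alcohol F12. TEMPO/PhI(OAc)2 in aqueous MeCN gives the pentakis-TBS acid F13. HF·pyridine in THF/pyridine then gives 31 with only volatile by-products.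

## Further compounds

F1 | step 8 | benzyl(ethynyl)dimethylsilane | C#C[Si](C)(C)Cc1ccccc1
F2 | step 8 | {[benzyl(dimethyl)silyl]ethynyl}(chloro)dimethylsilane | C[Si](C)(Cl)C#C[Si](C)(C)Cc1ccccc1
F3 | step 8 | benzyl{[({(1S,2R)-1-[3,4-bis(benzyloxy)phenyl]-5-[(tert-butyldimethylsilyl)oxy]-2-{[(4-methoxybenzyl)oxy]methyl}pent-3-yn-1-yl}oxy)dimethylsilyl]ethynyl}dimethylsilane | CC(C)(C)[Si](C)(C)OCC#C[C@H](COCc1ccc(OC)cc1)[C@@H](c1ccc(OCc2ccccc2)c(OCc2ccccc2)c1)O[Si](C)(C)C#C[Si](C)(C)Cc1ccccc1
F4 | step 8 | (3S,4R)-8-[benzyl(dimethyl)silyl]-3-[3,4-bis(benzyloxy)phenyl]-5-{[(tert-butyldimethylsilyl)oxy]methyl}-4-{[(4-methoxybenzyl)oxy]methyl}-1,1-dimethyl-3,4-dihydro-1H-2,1-benzoxasiline | CC(C)(C)[Si](C)(C)OCc1ccc([Si](C)(C)Cc3ccccc3)c2c1[C@H](COCc1ccc(OC)cc1)[C@@H](c1ccc(OCc3ccccc3)c(OCc3ccccc3)c1)O[Si]2(C)C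
F5 | step 8 | (1S,2R)-2-{3-[benzyl(dimethyl)silyl]-6-{[(tert-butyldimethylsilyl)oxy]methyl}-2-hydroxyphenyl}-1-[3,4-bis(benzyloxy)phenyl]-3-[(4-methoxybenzyl)oxy]propan-1-ol | CC(C)(C)[Si](C)(C)OCc1ccc([Si](C)(C)Cc3ccccc3)c(O)c1[C@H](COCc1ccc(OC)cc1)[C@@H](c1ccc(OCc3ccccc3)c(OCc3ccccc3)c1)O
F6 | step 5 | (2S)-5-[(tert-butyldimethylsilyl)oxy]-1-[(4-methoxybenzyl)oxy]pent-3-yn-2-yl methyl carbonate | CC(C)(C)[Si](C)(C)OCC#C[C@H](OC(=O)OC)COCc1ccc(OC)cc1
F7 | step 5 | 2-{(aR)-1-[(tert-butyldimethylsilyl)oxy]-5-[(4-methoxybenzyl)oxy]penta-2,3-dien-2-yl}-4,4,5,5-tetramethyl-1,3,2-dioxaborolane | CC1(C)OB(OC1(C)C)C(CO[Si](C)(C)C(C)(C)C)=[C@]=C(COCc1ccc(OC)cc1)[H]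
F8 | step 9 | ({[(1S,2R)-1-[3,4-bis(benzyloxy)phenyl]-5-[(tert-butyldimethylsilyl)oxy]-2-{[(4-methoxybenzyl)oxy]methyl}pent-3-yn-1-yl]oxy}ethynyl)(isopropoxy)dimethylsilane | CC(C)(C)[Si](C)(C)OCC#C[C@H](COCc1ccc(OC)cc1)[C@@H](c1ccc(OCc2ccccc2)c(OCc2ccccc2)c1)OC#C[Si](C)(C)OC(C)C
F9 | step 9 | (2S,3R)-2-[3,4-bis(benzyloxy)phenyl]-4-{[(tert-butyldimethylsilyl)oxy]methyl}-7-[isopropoxy(dimethyl)silyl]-3-{[(4-methoxybenzyl)oxy]methyl}-2,3-dihydro-1-benzofuran | CC(C)(C)[Si](C)(C)OCc1ccc([Si](C)(C)OC(C)C)c2c1[C@H](COCc1ccc(OC)cc1)[C@@H](c1ccc(OCc3ccccc3)c(OCc3ccccc3)c1)O2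
F10 | step 18 | methyl (2R)-3-(3,4-dihydroxyphenyl)-2-{[(2E)-3-[(2S,3R)-2-(3,4-dihydroxyphenyl)-7-hydroxy-3-(hydroxymethyl)-2,3-dihydro-1-benzofuran-4-yl]prop-2-enoyl]oxy}propanoate | COC(=O)[C@@H](Cc1ccc(O)c(O)c1)OC(=O)/C=C/c1ccc(O)c2c1[C@H](CO)[C@@H](c1ccc(O)c(O)c1)O2
F11 | step 18 | hexakis(tert-butyldimethylsilyl) ether of F10 (five aryl silyl ethers and the C3 silyloxymethyl) | COC(=O)[C@@H](Cc1ccc(O[Si](C)(C)C(C)(C)C)c(O[Si](C)(C)C(C)(C)C)c1)OC(=O)/C=C/c1ccc(O[Si](C)(C)C(C)(C)C)c2c1[C@H](CO[Si](C)(C)C(C)(C)C)[C@@H](c1ccc(O[Si](C)(C)C(C)(C)C)c(O[Si](C)(C)C(C)(C)C)c1)O2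
F12 | step 18 | pentakis(aryl tert-butyldimethylsilyl) ether of F10 with free C3 hydroxymethyl | COC(=O)[C@@H](Cc1ccc(O[Si](C)(C)C(C)(C)C)c(O[Si](C)(C)C(C)(C)C)c1)OC(=O)/C=C/c1ccc(O[Si](C)(C)C(C)(C)C)c2c1[C@H](CO)[C@@H](c1ccc(O[Si](C)(C)C(C)(C)C)c(O[Si](C)(C)C(C)(C)C)c1)O2
F13 | step 18 | pentakis(aryl tert-butyldimethylsilyl) ether of 31 ((2S,3S)-3-carboxylic acid) | COC(=O)[C@@H](Cc1ccc(O[Si](C)(C)C(C)(C)C)c(O[Si](C)(C)C(C)(C)C)c1)OC(=O)/C=C/c1ccc(O[Si](C)(C)C(C)(C)C)c2c1[C@H](C(=O)O)[C@@H](c1ccc(O[Si](C)(C)C(C)(C)C)c(O[Si](C)(C)C(C)(C)C)c1)O2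
A1 | alternative 1 | (2R)-3-(3,4-dihydroxyphenyl)-2-(6-formyl-2,3-dihydroxyphenyl)propanoic acid | O=Cc1ccc(O)c(O)c1[C@H](C(=O)O)Cc1ccc(O)c(O)c1
A2 | alternative 1 | (2S,3S)-2-(3,4-dihydroxyphenyl)-4-formyl-7-hydroxy-2,3-dihydro-1-benzofuran-3-carboxylic acid | O=Cc1ccc(O)c2c1[C@H](C(=O)O)[C@@H](c1ccc(O)c(O)c1)O2
A3 | alternative 2 | (1S,2R)-1-[3,4-bis(benzyloxy)phenyl]-2-(3-bromo-2-fluorophenyl)-3-[(tert-butyldimethylsilyl)oxy]propan-1-ol | Fc1c(Br)cccc1[C@H](CO[Si](C)(C)C(C)(C)C)[C@@H](c1ccc(OCc2ccccc2)c(OCc2ccccc2)c1)O
A4 | alternative 2 | (2S,3R)-2-[3,4-bis(benzyloxy)phenyl]-3-{[(tert-butyldimethylsilyl)oxy]methyl}-2,3-dihydro-1-benzofuran-7-ol | c1ccc(O)c2c1[C@H](CO[Si](C)(C)C(C)(C)C)[C@@H](c1ccc(OCc3ccccc3)c(OCc3ccccc3)c1)O2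
A5 | alternative 3 | 4-benzyl-3-{(2E)-3-[3-(benzyloxy)-4-hydroxyphenyl]prop-2-enoyl}-1,3-oxazolidin-2-one (one enantiomer; configuration of the auxiliary not encoded in the SMILES of A5 and A7) | O=C(/C=C/c1ccc(O)c(OCc2ccccc2)c1)N1C(=O)OCC1Cc1ccccc1
A6 | alternative 3 | tert-butyl (2E)-3-[4-(benzyloxy)-2-bromo-5-hydroxyphenyl]prop-2-enoate | CC(C)(C)OC(=O)/C=C/c1cc(O)c(OCc2ccccc2)cc1Br
A7 | alternative 3 | tert-butyl (2E)-3-[(2S,3S)-3-[(4-benzyl-2-oxo-1,3-oxazolidin-3-yl)carbonyl]-7-(benzyloxy)-2-[3-(benzyloxy)-4-hydroxyphenyl]-5-bromo-2,3-dihydro-1-benzofuran-4-yl]prop-2-enoate | CC(C)(C)OC(=O)/C=C/c1c(Br)cc(OCc3ccccc3)c2c1[C@H](C(=O)N1C(=O)OCC1Cc1ccccc1)[C@@H](c1ccc(O)c(OCc3ccccc3)c1)O2
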